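**Plan**

- Retrosynthesis (isoquinoline locants C1, N2, C3, C4, C4a, C5–C8, C8a; C1' is the naphthalene carbon bonded to C5): cut the aryl–aryl bond C5–C1' first (Suzuki–Miyaura), then N–CH3 and C1–H, then the ring bond C1–N together with C3–N. This leaves an achiral 1,5-diketone, an amine donor and a naphthyl boronate.
- Enabling feature: C1 and C3 of the nitrogen ring stand 1,5 to each other across the C8a–C4a edge of the benzene ring, so the heterocycle is the cyclic imine of a diketone. Its C3 ketone is a free benzyl methyl ketone; its C1 ketone is a shielded 2,6-disubstituted acetophenone.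
- Forward, isoquinoline half: acetylation of 3,5-dimethoxyphenylacetone gives the diketone; an (S)-selective ω-transaminase (pyridoxal-phosphate-dependent amine transaminase) aminates C3 and the amine closes the ring onto C1; NaBH4 reduction, N-methylation and C5 iodination follow.
- Forward, naphthalene half: Stobbe condensation and ring closure from 2-bromo-5-methoxybenzaldehyde build the second benzene ring; the bromine steers that closure and later becomes the boronate. The two halves are joined in the last step, so the enzyme sees only a small substrate.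
- Stereochemistry: C3 (S) comes from the enzyme; C1 (R) comes from substrate-controlled hydride addition to the cyclic imine, cis to the C3 methyl group.

Key step: step 2

Assumption: the structure as given fixes C1 (R) and C3 (S) but no sense of twist for the hindered aryl–aryl axis, so the axis is left open and both rotational isomers that the last step can give (separable by chromatography if they do not interconvert) are taken to answer the structure.

**Route**

Step 1
Reactants: 1 1-(3,5-dimethoxyphenyl)propan-2-one
Product: 3 1-(2-acetyl-3,5-dimethoxyphenyl)propan-2-one, via benzopyrylium tetrafluoroborate 2 (not isolated)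
Conditions: Ac2O, HBF4·OEt2, 0 °C to rt; then NaOAc, H2O/acetone, rt
Reagents that add atoms: acetic anhydride CC(=O)OC(C)=O; water O
Why: Friedel–Crafts acetylation should take the ring position ortho to the acetonyl arm and para to a methoxy group, because only there can the new ketone close with the side-chain ketone to the aromatic 2-benzopyrylium cation 2 that drains the reversible acylation, and mild aqueous base then reopens 2 through its pseudobase to the 1,5-diketone without the stronger base that would bring on aldol closure to a naphthol.

Step 2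
Reactants: 3 1-(2-acetyl-3,5-dimethoxyphenyl)propan-2-one
Product: 5 (3S)-6,8-dimethoxy-1,3-dimethyl-3,4-dihydroisoquinoline, via amino ketone 4 (not isolated)
Conditions: (S)-selective ω-transaminase (Chromobacterium violaceum type, isopropylamine-tolerant, lyophilised cell-free extract), pyridoxal 5'-phosphate (1 mM), i-PrNH2·HCl (5 equiv), HEPES buffer pH 7.5, DMSO (10% v/v), 30 °C; then NaOH to pH 11, extraction with EtOAc
Reagents that add atoms: isopropylamine CC(C)N
Why: The pyridoxal phosphate cofactor of the transaminase is charged by isopropylamine to its pyridoxamine form, which condenses with the unhindered benzyl methyl ketone of 3 and, after a 1,3-prototropic shift in the active site, releases the primary amine 4; the nitrogen of 4 then adds to the neighbouring aryl ketone carbon and the carbinolamine loses water, which forms the ring bond C1–N as a C=N bond and removes 4 from the transamination equilibrium. The closest known reaction type is the transaminase-triggered monoamination and spontaneous cyclisation of 1,4- and 1,5-diketones to 1-pyrrolines and 1-piperideines, including cases in which an alkyl methyl ketone is aminated and the ring closes onto an aryl ketone. The six-membered nitrogen ring closes by 6-exo-trig addition of the amine to the carbonyl group followed by dehydration. The only new stereocenter, C3, is set by the enzyme, whose small pocket takes the methyl group and whose large pocket takes the arylmethyl group, so that the amino group is delivered to one face only and the (S) amine results, as with phenylacetone itself. The step needs regioselectivity between two methyl ketones, and the substrate secures it because the C1 ketone is a 2,6-disubstituted acetophenone, flanked by the C8 methoxy group and the C4 methylene arm and deactivated as a vinylogous ester by the C6 and C8 methoxy groups, so that it is refused as a transaminase substrate yet still serves as the internal electrophile. A pH near 7.5, at which isopropylamine is almost fully protonated, should hold back the non-enzymatic condensation of the diketone with the donor and its aldol closure to a naphthol.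

Step 3
Reactants: 5 (3S)-6,8-dimethoxy-1,3-dimethyl-3,4-dihydroisoquinoline
Product: 6 (1R,3S)-6,8-dimethoxy-1,3-dimethyl-1,2,3,4-tetrahydroisoquinoline
Conditions: NaBH4, MeOH, 0 °C to rt
Reagents that add atoms: none
Why: Hydride reduction of the cyclic imine should give the 1,3-cis product, since the half-chair holds the C3 methyl group pseudo-equatorial and hydride adds axially to C1 from the face that bears the axial C3 hydrogen (anti to the C3 methyl group), which sets C1 as (R) next to C3 (S), the usual outcome for 1,3-dimethyl-3,4-dihydroisoquinolines.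

Step 4
Reactants: 6 (1R,3S)-6,8-dimethoxy-1,3-dimethyl-1,2,3,4-tetrahydroisoquinoline
Product: 7 (1R,3S)-6,8-dimethoxy-1,2,3-trimethyl-1,2,3,4-tetrahydroisoquinoline
Conditions: HCHO (37% aq.), NaBH(OAc)3, ClCH2CH2Cl, rt
Reagents that add atoms: formaldehyde C=O
Why: Reductive amination (iminium formation with formaldehyde and hydride transfer from NaBH(OAc)3) methylates the hindered secondary amine without quaternisation and touches neither stereocenter.

Step 5
Reactants: 7 (1R,3S)-6,8-dimethoxy-1,2,3-trimethyl-1,2,3,4-tetrahydroisoquinoline
Product: 8 (1R,3S)-5-iodo-6,8-dimethoxy-1,2,3-trimethyl-1,2,3,4-tetrahydroisoquinoline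
Conditions: N-iodosuccinimide (1.05 equiv), CF3CO2H (2 equiv), MeCN, 0 °C to rt
Reagents that add atoms: N-iodosuccinimide O=C1CCC(=O)N1I
Why: Electrophilic aromatic iodination of the ammonium trifluoroacetate (protonation shields the amine from oxidation) should go to C5, which is para to the C8 methoxy and ortho to the C6 methoxy group, the position of a resorcinol dimethyl ether that halogenates first, in preference to C7 between the two methoxy groups.

Step 6
Reactants: 9 2-bromo-5-methoxybenzaldehyde; 10 dimethyl succinate
Product: 11 (3E)-4-(2-bromo-5-methoxyphenyl)-3-(methoxycarbonyl)but-3-enoic acid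
Conditions: NaOMe, MeOH, reflux; then aq. HCl
Reagents that add atoms: none
Why: Stobbe condensation, in which the succinate enolate adds to the aldehyde, the alkoxide lactonises to a paraconate and base-induced opening of this lactone gives the half ester with the (E) double bond, the aryl group lying cis to the CH2CO2H arm as the next ring closure needs.

Step 7
Reactants: 11 (3E)-4-(2-bromo-5-methoxyphenyl)-3-(methoxycarbonyl)but-3-enoic acid
Product: 12 methyl 4-acetoxy-8-bromo-5-methoxynaphthalene-2-carboxylate
Conditions: Ac2O, NaOAc, 140 °C
Reagents that add atoms: acetic anhydride CC(=O)OC(C)=O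
Why: The mixed anhydride of the acid acylates the aryl ring intramolecularly (Friedel–Crafts type benzannulation of a Stobbe half ester) at the only free ortho position, which is activated by the neighbouring methoxy group while the bromine blocks the other one, and the naphthol formed by enolisation is acetylated in the same pot.

Step 8
Reactants: 12 methyl 4-acetoxy-8-bromo-5-methoxynaphthalene-2-carboxylate
Product: 14 methyl 8-bromo-4,5-dimethoxynaphthalene-2-carboxylate, via naphthol 13 (not isolated)
Conditions: K2CO3, MeOH, rt; evaporation; then MeI, DMF, rt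
Reagents that add atoms: iodomethane CI
Why: Methanolysis of the aryl acetate under K2CO3 frees the peri-hydroxy naphtholate, which is then O-methylated by MeI in a Williamson ether synthesis, while the methyl ester is unchanged in methanol.

Step 9
Reactants: 14 methyl 8-bromo-4,5-dimethoxynaphthalene-2-carboxylate
Product: 15 (8-bromo-4,5-dimethoxynaphthalen-2-yl)methanol
Conditions: i-Bu2AlH (2.5 equiv), CH2Cl2, −78 to 0 °C; aq. potassium sodium tartrate
Reagents that add atoms: none
Why: Ester reduction with i-Bu2AlH stops cleanly at the primary benzylic alcohol and leaves the aryl bromide and the methyl ethers untouched.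

Step 10
Reactants: 15 (8-bromo-4,5-dimethoxynaphthalen-2-yl)methanol
Product: 17 1-bromo-4,5-dimethoxy-7-methylnaphthalene, via benzylic mesylate 16 (not isolated)
Conditions: MsCl, Et3N, THF, 0 °C; filtration of Et3NHCl under N2; then LiBHEt3, 0 °C to rt
Reagents that add atoms: none
Why: Deoxygenation by activation and hydride displacement, in which the primary benzylic mesylate is displaced in an SN2 reaction by the hydride of LiBHEt3, a reagent that does not attack the aryl bromide at this temperature.

Step 11
Reactants: 17 1-bromo-4,5-dimethoxy-7-methylnaphthalene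
Product: 19 2-(4,5-dimethoxy-7-methylnaphthalen-1-yl)-4,4,5,5-tetramethyl-1,3,2-dioxaborolane, via aryllithium 18 (not isolated)
Conditions: n-BuLi, THF, −78 °C; then 2-isopropoxy-4,4,5,5-tetramethyl-1,3,2-dioxaborolane, −78 °C to rt; then H2O
Reagents that add atoms: 2-isopropoxy-4,4,5,5-tetramethyl-1,3,2-dioxaborolane CC(C)OB1OC(C)(C)C(C)(C)O1
Why: Bromine–lithium exchange is faster at −78 °C than ortho-lithiation next to the methoxy groups, and the aryllithium is trapped at boron by the isopropoxy pinacol borate to give the pinacol boronate (lithiation–borylation).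

Step 12
Reactants: 8 (1R,3S)-5-iodo-6,8-dimethoxy-1,2,3-trimethyl-1,2,3,4-tetrahydroisoquinoline; 19 2-(4,5-dimethoxy-7-methylnaphthalen-1-yl)-4,4,5,5-tetramethyl-1,3,2-dioxaborolane
Product: 20 (1R,3S)-5-(4,5-dimethoxy-7-methylnaphthalen-1-yl)-6,8-dimethoxy-1,2,3-trimethyl-1,2,3,4-tetrahydroisoquinoline
Conditions: Pd(OAc)2 (5 mol%), SPhos (10 mol%), K3PO4, toluene/H2O, 100 °C
Reagents that add atoms: none
Why: Suzuki–Miyaura coupling, in which the zerovalent palladium species formed from Pd(OAc)2 and the bulky biaryl phosphine SPhos adds oxidatively to the electron-rich aryl iodide and allows transmetalation and reductive elimination to the tri-ortho-substituted biaryl, the free tertiary amine and both stereocenters being inert and the new axis being formed without control, in line with the assumption above.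

**Compound list**

1 | 1-(3,5-dimethoxyphenyl)propan-2-one | CC(=O)Cc1cc(OC)cc(OC)c1 | starting material
2 | 6,8-dimethoxy-1,3-dimethylisochromenylium (2-benzopyrylium) tetrafluoroborate | Cc1cc2cc(OC)cc(OC)c2c(C)[o+]1.F[B-](F)(F)F | intermediate
3 | 1-(2-acetyl-3,5-dimethoxyphenyl)propan-2-one | CC(=O)Cc1cc(OC)cc(OC)c1C(C)=O | intermediate
4 | 1-[2-[(2S)-2-aminopropyl]-4,6-dimethoxyphenyl]ethan-1-one | C[C@H](N)Cc1cc(OC)cc(OC)c1C(C)=O | intermediate
5 | (3S)-6,8-dimethoxy-1,3-dimethyl-3,4-dihydroisoquinoline | C[C@H]1Cc2cc(OC)cc(OC)c2C(C)=N1 | intermediate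
6 | (1R,3S)-6,8-dimethoxy-1,3-dimethyl-1,2,3,4-tetrahydroisoquinoline (1,3-cis) | COc1cc(OC)c2c(c1)C[C@H](C)N[C@@H]2C | intermediate
7 | (1R,3S)-6,8-dimethoxy-1,2,3-trimethyl-1,2,3,4-tetrahydroisoquinoline | COc1cc(OC)c2c(c1)C[C@H](C)N(C)[C@@H]2C | intermediate
8 | (1R,3S)-5-iodo-6,8-dimethoxy-1,2,3-trimethyl-1,2,3,4-tetrahydroisoquinoline | COc1cc(OC)c2c(c1I)C[C@H](C)N(C)[C@@H]2C | intermediate
9 | 2-bromo-5-methoxybenzaldehyde | COc1ccc(Br)c(C=O)c1 | starting material
10 | dimethyl succinate | COC(=O)CCC(=O)OC | starting material
11 | (3E)-4-(2-bromo-5-methoxyphenyl)-3-(methoxycarbonyl)but-3-enoic acid | COC(=O)/C(CC(=O)O)=C/c1cc(OC)ccc1Br | intermediate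
12 | methyl 4-acetoxy-8-bromo-5-methoxynaphthalene-2-carboxylate | COC(=O)c1cc(OC(C)=O)c2c(OC)ccc(Br)c2c1 | intermediate
13 | methyl 8-bromo-4-hydroxy-5-methoxynaphthalene-2-carboxylate (formed as its potassium salt) | COC(=O)c1cc(O)c2c(OC)ccc(Br)c2c1 | intermediate
14 | methyl 8-bromo-4,5-dimethoxynaphthalene-2-carboxylate | COC(=O)c1cc(OC)c2c(OC)ccc(Br)c2c1 | intermediate
15 | (8-bromo-4,5-dimethoxynaphthalen-2-yl)methanol | OCc1cc(OC)c2c(OC)ccc(Br)c2c1 | intermediate
16 | (8-bromo-4,5-dimethoxynaphthalen-2-yl)methyl methanesulfonate | CS(=O)(=O)OCc1cc(OC)c2c(OC)ccc(Br)c2c1 | intermediate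
17 | 1-bromo-4,5-dimethoxy-7-methylnaphthalene | Cc1cc(OC)c2c(OC)ccc(Br)c2c1 | intermediate
18 | (4,5-dimethoxy-7-methylnaphthalen-1-yl)lithium | [Li]c1ccc(OC)c2c(OC)cc(C)cc12 | intermediate
19 | 2-(4,5-dimethoxy-7-methylnaphthalen-1-yl)-4,4,5,5-tetramethyl-1,3,2-dioxaborolane | Cc1cc(OC)c2c(OC)ccc(B3OC(C)(C)C(C)(C)O3)c2c1 | intermediate
20 | (1R,3S)-5-(4,5-dimethoxy-7-methylnaphthalen-1-yl)-6,8-dimethoxy-1,2,3-trimethyl-1,2,3,4-tetrahydroisoquinoline | COc1cc(OC)c2c(c1-c1ccc(OC)c3c(OC)cc(C)cc13)C[C@H](C)N(C)[C@@H]2C | target

**Count and risks**

Total step count: 12. Longest linear sequence: 7 steps (steps 6 to 12, from 9 to 20).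

Steps most likely to fail:

1. Step 2. The enzyme may turn over the ortho-acylated benzyl ketone too slowly, so that non-enzymatic condensation of the diketone with the amine donor or aldol ring closure outruns the transamination. The fallback sets out from 1 and comes back at 5. Reductive amination of 1 with (S)-1-phenylethylamine (H2, Raney Ni, EtOH) should favour the (S,S) secondary amine (2S)-1-(3,5-dimethoxyphenyl)-N-[(1S)-1-phenylethyl]propan-2-amine F1, which is purified by crystallisation of its hydrochloride. Hydrogenolysis (H2, Pd/C, MeOH) removes the auxiliary and gives (2S)-1-(3,5-dimethoxyphenyl)propan-2-amine F2. Acetylation (Ac2O, Et3N, CH2Cl2) gives N-[(2S)-1-(3,5-dimethoxyphenyl)propan-2-yl]acetamide F3. Bischler–Napieralski cyclisation (POCl3, MeCN, reflux) then closes the ring at C1–C8a and gives 5.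

2. Step 12. Transmetalation at the hindered, electron-rich boronate may be slow enough for protodeboronation to take over. The fallback sets out from 17 and 8 and comes back at 20. Bromine–lithium exchange of 17 (n-BuLi, THF, −78 °C, through 18) and transmetalation with ZnCl2 give (4,5-dimethoxy-7-methylnaphthalen-1-yl)zinc chloride F4. This is joined to 8 in a Negishi coupling (Pd2(dba)3, RuPhos, THF/NMP, 70 °C). The arylzinc transmetalates without base or water, and the boronate 19 is not needed.

3. Step 1. Acetylation may go to the position between the two methoxy groups or occur twice, or the diketone may close by aldol reaction to a naphthol while the pyrylium salt is hydrolysed. The fallback sets out from 1 and comes back at 3. Ketalisation (ethylene glycol, TsOH, toluene, removal of water) gives 2-[(3,5-dimethoxyphenyl)methyl]-2-methyl-1,3-dioxolane F5. Bromination with N-bromosuccinimide in MeCN, para to a methoxy group and ortho to the side chain, gives 2-[(2-bromo-3,5-dimethoxyphenyl)methyl]-2-methyl-1,3-dioxolane F6. Bromine–lithium exchange (n-BuLi, THF, −78 °C) gives [2,4-dimethoxy-6-[(2-methyl-1,3-dioxolan-2-yl)methyl]phenyl]lithium F7. Acetylation of F7 with N-methoxy-N-methylacetamide gives 1-[2,4-dimethoxy-6-[(2-methyl-1,3-dioxolan-2-yl)methyl]phenyl]ethan-1-one F8. Mild hydrolysis of the ketal (pyridinium p-toluenesulfonate, acetone/H2O) gives 3.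

**Further compounds**

F1 | step 2 | (2S)-1-(3,5-dimethoxyphenyl)-N-[(1S)-1-phenylethyl]propan-2-amine | C[C@H](N[C@@H](C)c1ccccc1)Cc1cc(OC)cc(OC)c1
F2 | step 2 | (2S)-1-(3,5-dimethoxyphenyl)propan-2-amine | C[C@H](N)Cc1cc(OC)cc(OC)c1
F3 | step 2 | N-[(2S)-1-(3,5-dimethoxyphenyl)propan-2-yl]acetamide | C[C@H](NC(C)=O)Cc1cc(OC)cc(OC)c1
F4 | step 12 | (4,5-dimethoxy-7-methylnaphthalen-1-yl)zinc chloride | Cc1cc(OC)c2c(OC)ccc([Zn]Cl)c2c1
F5 | step 1 | 2-[(3,5-dimethoxyphenyl)methyl]-2-methyl-1,3-dioxolane | CC1(Cc2cc(OC)cc(OC)c2)OCCO1
F6 | step 1 | 2-[(2-bromo-3,5-dimethoxyphenyl)methyl]-2-methyl-1,3-dioxolane | CC1(Cc2cc(OC)cc(OC)c2Br)OCCO1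
F7 | step 1 | [2,4-dimethoxy-6-[(2-methyl-1,3-dioxolan-2-yl)methyl]phenyl]lithium | [Li]c1c(OC)cc(OC)cc1CC1(C)OCCO1
F8 | step 1 | 1-[2,4-dimethoxy-6-[(2-methyl-1,3-dioxolan-2-yl)methyl]phenyl]ethan-1-one | CC(=O)c1c(OC)cc(OC)cc1CC1(C)OCCO1
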